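**Plan**
- Cuts, in retrosynthetic order: (i) the O–C(CH3)2 bond of the 2H-pyran fused to ring B, with two H returned, which leads to (2S)-7,4'-dihydroxy-6,3'-diprenylflavanone. (ii) C2–C1' between the stereocentre and ring B. (iii) O1–C2 and C2–C3 of the pyranone. (iv) The two aryl–prenyl bonds at C6 and C3'.
- Forward: rings A and B are bought as benzene derivatives and each is C-prenylated. The pyranone ring C is closed on ring A as a chromone, ring B is joined at C2, and the 2,2-dimethyl-2H-pyran is closed last.
- Enabling feature: on ring B the 4'-OH lies ortho to the C3'-prenyl group and is not conjugated with C4=O. Loss of hydride from benzylic C1'' gives the 1-oxatriene O=C4'–C3'=C1''–C2''=C3''(CH3)2, which closes by 6π electrocyclisation.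
- Ring A carries the same 1,2-pair (7-OH/6-prenyl), but there 7-OH is para to C4=O, a vinylogous acid. An FAD-dependent BBE-like oxidocyclase is asked to tell the two pairs apart on the unprotected diphenol, so both phenols share one protecting group and both C5 units one oxidation level.
- Stereochemistry: the only centre, C2 (S), comes from the chiral ligand in a Rh(I)-catalysed 1,4-addition of the arylboronic acid to the chromone. All later steps are acidic or near neutral, which avoids retro-oxa-Michael racemisation.

Key step: step 9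

Assumption: a BBE-like oxidocyclase that turns over the diprenylflavanone is taken to be found by screening recombinant class members and variants; the (S)-ligand in step 7 is assigned by analogy with cyclic enones and would be exchanged for its antipode if the sense were opposite.

Step 1
Reactants: 1 2,4-dihydroxyacetophenone; 2 2-methylbut-3-en-2-ol
Product: 3 1-[2,4-dihydroxy-5-(3-methylbut-2-en-1-yl)phenyl]ethanone
Conditions: BF3·OEt2 (0.3 equiv), 1,4-dioxane, rt
Reagents that add atoms: none
Why: Friedel–Crafts prenylation in which the dimethylallyl cation from 2 attacks C5, which is activated by both hydroxyls like C3 but is not flanked by two substituents; the reaction has close precedent on this ketone, and the C3 isomer is removed by chromatography.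

Step 2
Reactants: 3 1-[2,4-dihydroxy-5-(3-methylbut-2-en-1-yl)phenyl]ethanone
Product: 4 1-[2-hydroxy-4-(methoxymethoxy)-5-(3-methylbut-2-en-1-yl)phenyl]ethanone
Conditions: MOMCl (1.1 equiv), K2CO3, acetone, 0 °C to rt
Reagents that add atoms: chloromethyl methyl ether (MOMCl) COCCl
Why: Williamson-type O-alkylation that should be selective because the 2-OH is held in a hydrogen bond to the acetyl C=O, so only the free, more acidic 4-OH reacts under weak base.

Step 3
Reactants: 4 1-[2-hydroxy-4-(methoxymethoxy)-5-(3-methylbut-2-en-1-yl)phenyl]ethanone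
Product: 6 7-(methoxymethoxy)-6-(3-methylbut-2-en-1-yl)-4H-chromen-4-one, via enaminone 5 (not isolated)
Conditions: DMF-DMA, toluene, 100 °C; evaporate; AcOH, 60 °C
Reagents that add atoms: N,N-dimethylformamide dimethyl acetal COC(OC)N(C)C
Why: Enaminone route to chromones, in which the methyl ketone condenses with the amide acetal to 5 and weak acid then triggers 6-endo addition of the 2-OH to the β-carbon with loss of dimethylamine, which buffers the medium so that the aryl MOM ether and the prenyl group should survive.

Step 4
Reactants: 7 4-bromophenol; 8 prenyl bromide (1-bromo-3-methylbut-2-ene)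
Product: 9 4-bromo-2-(3-methylbut-2-en-1-yl)phenol
Conditions: NaH, toluene, 0 °C to rt
Reagents that add atoms: none
Why: ortho-C-alkylation of a sodium phenoxide tight ion pair in a non-polar solvent, where sodium bridges oxygen and bromide and steers the primary carbon of 8 to the ortho position, the para position being blocked by bromine.

Step 5
Reactants: 9 4-bromo-2-(3-methylbut-2-en-1-yl)phenol
Product: 10 4-bromo-1-(methoxymethoxy)-2-(3-methylbut-2-en-1-yl)benzene
Conditions: NaH, MOMCl, THF, 0 °C
Reagents that add atoms: chloromethyl methyl ether (MOMCl) COCCl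
Why: Standard MOM protection of a phenoxide, which removes the acidic proton before metalation and uses the same group as on ring A so that one operation frees both phenols later.

Step 6
Reactants: 10 4-bromo-1-(methoxymethoxy)-2-(3-methylbut-2-en-1-yl)benzene
Product: 13 [4-(methoxymethoxy)-3-(3-methylbut-2-en-1-yl)phenyl]boronic acid, via aryllithium 11 (not isolated), via lithium aryltriisopropoxyborate 12 (not isolated)
Conditions: n-BuLi, THF, −78 °C; B(OiPr)3, −78 °C to rt; 1 M HCl to pH 5, 0 °C
Reagents that add atoms: triisopropyl borate CC(C)OB(OC(C)C)OC(C)C; water O; n-butyllithium [Li]CCCC (lithium of 11 and 12 only)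
Why: Bromine–lithium exchange at −78 °C is faster than MOM-directed ortho-lithiation or allylic deprotonation, and electrophilic borylation followed by brief cold hydrolysis is the standard access to arylboronic acids.

Step 7
Reactants: 6 7-(methoxymethoxy)-6-(3-methylbut-2-en-1-yl)-4H-chromen-4-one; 13 [4-(methoxymethoxy)-3-(3-methylbut-2-en-1-yl)phenyl]boronic acid
Product: 14 (2S)-7-(methoxymethoxy)-2-[4-(methoxymethoxy)-3-(3-methylbut-2-en-1-yl)phenyl]-6-(3-methylbut-2-en-1-yl)chroman-4-one
Conditions: [Rh(OH)((S)-MeO-F12-BIPHEP)]2 (1.5 mol %), 13 (2 equiv), CH2Cl2/H2O 10:1, 20 °C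
Reagents that add atoms: none
Why: Hayashi–Miyaura Rh(I)-catalysed asymmetric 1,4-addition of an arylboronic acid to a 4-chromone, with close precedent for oxygenated chromones; the (S)-configured electron-poor biaryl bisphosphine shields one face of the bound C2=C3 bond so that aryl migration should set C2 as S, and the mild base-free medium suppresses enolate ring opening and 1,2-addition.

Step 8
Reactants: 14 (2S)-7-(methoxymethoxy)-2-[4-(methoxymethoxy)-3-(3-methylbut-2-en-1-yl)phenyl]-6-(3-methylbut-2-en-1-yl)chroman-4-one
Product: 15 (2S)-7-hydroxy-2-[4-hydroxy-3-(3-methylbut-2-en-1-yl)phenyl]-6-(3-methylbut-2-en-1-yl)chroman-4-one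
Conditions: cat. conc. HCl, MeOH, 40 °C
Reagents that add atoms: none
Why: Acid-catalysed acetal exchange removes both MOM groups at once, a deprotection widely used on C-prenylated flavonoids; C2 is configurationally stable in acid, and dilute acid at moderate temperature should not close the o-prenylphenols to chromans.

Step 9
Reactants: 15 (2S)-7-hydroxy-2-[4-hydroxy-3-(3-methylbut-2-en-1-yl)phenyl]-6-(3-methylbut-2-en-1-yl)chroman-4-one
Product: 17 dinklagin A, via ring-B o-quinone methide 16 (not isolated)
Conditions: FAD-dependent BBE-like oxidocyclase (recombinant, variant selected on 15), catalase, air, Na citrate buffer pH 5.5, 10 % DMSO, 30 °C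
Reagents that add atoms: none
Why: Proposed new method: in the active site the 4'-OH of ring B is deprotonated by the catalytic base while the benzylic C1''–H of the 3'-prenyl group passes as hydride to N5 of the covalently bound FAD, giving the (Z)-o-quinone methide 16 (1-oxatriene O=C4'–C3'=C1''–C2''=C3''), which closes the O–C3'' bond by a thermally allowed 6π-oxa-electrocyclisation with rearomatisation of ring B, the reduced flavin being re-oxidised by O2 to H2O2 that catalase destroys. The closest known reaction type is the oxidative cyclisation of ortho-geranyl and ortho-farnesyl resorcylic acids to 2H-chromenes by the BBE-like enzymes cannabichromenic acid synthase and daurichromenic acid synthase, and quinone oxidants such as DDQ run the same hydride abstraction/electrocyclisation on o-prenylphenols without built-in site control; new here is the substrate class, a neutral C-prenylated flavanone with two competing o-prenylphenol units. One ring is closed, the 2,2-dimethyl-2H-pyran, in a pericyclic (6π, formally 6-endo) mode. No new stereocentre arises because C3'' bears two methyl groups, and the existing C2 centre is remote from the reacting atoms and is kept from retro-oxa-Michael epimerisation by the acidic buffer. The selectivity needed is site selectivity for the ring B pair 4'-OH/3'-prenyl over the ring A pair 7-OH/6-prenyl: in ring A the oxygen lone pair is drawn into C4=O (7-OH para to the ketone), so its benzylic hydride is the poorer donor and its quinone methide the less stable, and the pocket adds shape recognition by taking up the slim p-alkylphenol end of 15 with the chromanone pointing to the entrance. Over-oxidation should stop at 17 because the product holds no free phenol on ring B.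

**Compound list**
1 | 2,4-dihydroxyacetophenone | CC(=O)c1ccc(O)cc1O | starting material
2 | 2-methylbut-3-en-2-ol | CC(C)(O)C=C | starting material
3 | 1-[2,4-dihydroxy-5-(3-methylbut-2-en-1-yl)phenyl]ethanone | CC(=O)c1cc(CC=C(C)C)c(O)cc1O | intermediate
4 | 1-[2-hydroxy-4-(methoxymethoxy)-5-(3-methylbut-2-en-1-yl)phenyl]ethanone | CC(=O)c1cc(CC=C(C)C)c(OCOC)cc1O | intermediate
5 | (E)-3-(dimethylamino)-1-[2-hydroxy-4-(methoxymethoxy)-5-(3-methylbut-2-en-1-yl)phenyl]prop-2-en-1-one (enaminone, not isolated) | CN(C)/C=C/C(=O)c1cc(CC=C(C)C)c(OCOC)cc1O | intermediate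
6 | 7-(methoxymethoxy)-6-(3-methylbut-2-en-1-yl)-4H-chromen-4-one | O=c1ccoc2cc(OCOC)c(CC=C(C)C)cc12 | intermediate
7 | 4-bromophenol | Oc1ccc(Br)cc1 | starting material
8 | prenyl bromide (1-bromo-3-methylbut-2-ene) | CC(C)=CCBr | starting material
9 | 4-bromo-2-(3-methylbut-2-en-1-yl)phenol | CC(C)=CCc1cc(Br)ccc1O | intermediate
10 | 4-bromo-1-(methoxymethoxy)-2-(3-methylbut-2-en-1-yl)benzene | CC(C)=CCc1cc(Br)ccc1OCOC | intermediate
11 | [4-(methoxymethoxy)-3-(3-methylbut-2-en-1-yl)phenyl]lithium (not isolated) | [Li]c1ccc(OCOC)c(CC=C(C)C)c1 | intermediate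
12 | lithium triisopropoxy[4-(methoxymethoxy)-3-(3-methylbut-2-en-1-yl)phenyl]borate (not isolated) | [Li+].CC(C)O[B-](OC(C)C)(OC(C)C)c1ccc(OCOC)c(CC=C(C)C)c1 | intermediate
13 | [4-(methoxymethoxy)-3-(3-methylbut-2-en-1-yl)phenyl]boronic acid | OB(O)c1ccc(OCOC)c(CC=C(C)C)c1 | intermediate
14 | (2S)-7-(methoxymethoxy)-2-[4-(methoxymethoxy)-3-(3-methylbut-2-en-1-yl)phenyl]-6-(3-methylbut-2-en-1-yl)chroman-4-one | CC(C)=CCc1cc2c(cc1OCOC)O[C@H](c1ccc(OCOC)c(CC=C(C)C)c1)CC2=O | intermediate
15 | (2S)-7-hydroxy-2-[4-hydroxy-3-(3-methylbut-2-en-1-yl)phenyl]-6-(3-methylbut-2-en-1-yl)chroman-4-one ((2S)-7,4'-dihydroxy-6,3'-diprenylflavanone) | CC(C)=CCc1cc2c(cc1O)O[C@H](c1ccc(O)c(CC=C(C)C)c1)CC2=O | intermediate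
16 | ring-B (Z)-o-quinone methide of 15: (2S)-7-hydroxy-6-(3-methylbut-2-en-1-yl)-2-[(3Z)-3-(3-methylbut-2-en-1-ylidene)-4-oxocyclohexa-1,5-dien-1-yl]chroman-4-one (enzyme-bound, not isolated) | CC(C)=CCc1cc2c(cc1O)O[C@H](C1=C/C(=C/C=C(C)C)C(=O)C=C1)CC2=O | intermediate
17 | dinklagin A, (2S)-2-(2,2-dimethyl-2H-chromen-6-yl)-7-hydroxy-6-(3-methylbut-2-en-1-yl)chroman-4-one | CC(C)=CCc1cc2c(cc1O)O[C@H](c1ccc3c(c1)C=CC(C)(C)O3)CC2=O | target

**Total step count:** 9
**Longest linear sequence:** 6 steps (1, 2, 3, 7, 8, 9; the branch 4, 5, 6, 7, 8, 9 is equally long)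

**Steps most likely to fail**

**Step 9 (Proposed new method).**
- What may go wrong: the bulky neutral flavanone may not be taken up or turned over. Site selectivity may be lost through dehydrogenation at the ring A prenyl group. The enzyme may be inactivated by the co-solvent needed to dissolve the substrate.
- The fallback uses known chemistry, sets out from 9 and 6 and comes back at 17.
- Phenol 9 would be silylated (TBSCl, imidazole, DMF) to tert-butyl[4-bromo-2-(3-methylbut-2-en-1-yl)phenoxy]dimethylsilane F1.
- This would be converted as in step 6 into {4-[(tert-butyldimethylsilyl)oxy]-3-(3-methylbut-2-en-1-yl)phenyl}boronic acid F2.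
- Addition to 6 as in step 7 would give the orthogonally protected (2S)-4'-(tert-butyldimethylsilyloxy)-7-(methoxymethoxy)-6,3'-diprenylflavanone F3.
- Et3N·3HF in THF would free only the ring B phenol to give (2S)-4'-hydroxy-7-(methoxymethoxy)-6,3'-diprenylflavanone F4, in which ring A cannot form a quinone methide.
- DDQ (toluene, rt to 60 °C), the known dehydrogenative cyclisation of o-prenylphenols, would close the pyran ring, still the last ring, to 7-O-(methoxymethyl)dinklagin A F5.
- HCl/MeOH as in step 8 would then give 17.

**Step 7.**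
- What may go wrong: carbometalation of the electron-rich 7-alkoxychromone may be slow, so that protodeboronation of the electron-rich boronic acid wins. β-Elimination of the enolate may open the ring to the chalcone and erode the enantiomeric purity.
- The fallback replaces the asymmetric C–C bond formation by a resolution. It sets out from 10 (through 11) and 4 and comes back at 14.
- Aryllithium 11 would be quenched with DMF to 4-(methoxymethoxy)-3-(3-methylbut-2-en-1-yl)benzaldehyde F6.
- Claisen–Schmidt condensation with 4 (KOH, EtOH, rt) would give (E)-2'-hydroxy-4,4'-bis(methoxymethoxy)-3,5'-diprenylchalcone F7.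
- NaOAc in refluxing EtOH would close it to racemic 7,4'-bis(methoxymethoxy)-6,3'-diprenylflavanone F8.
- Kinetic resolution by Noyori-type transfer hydrogenation (RuCl[(R,R)-TsDPEN](p-cymene), HCO2H/Et3N, EtOAc, rt) should reduce the (2R)-enantiomer to the cis-(2R,4R)-flavan-4-ol F9 and leave (2S)-ketone 14, which is separated by chromatography.

**Step 1.**
- What may go wrong: poor regioselectivity between C5 and C3, double prenylation, and acid-induced closure of the o-prenylphenol to a chroman.
- The fallback fixes the position with a halogen, sets out from 1 and comes back at 4.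
- Bromination (NBS, MeCN, 0 °C) should give 1-(5-bromo-2,4-dihydroxyphenyl)ethanone F10.
- Selective 4-O-protection as in step 2 would give 1-[5-bromo-2-hydroxy-4-(methoxymethoxy)phenyl]ethanone F11.
- Stille coupling with tributyl(3-methylbut-2-en-1-yl)stannane (Pd(PPh3)4, DMF, 100 °C) would deliver the linear prenyl arene 4.

**Further compounds**
F1 | step 9 | tert-butyl[4-bromo-2-(3-methylbut-2-en-1-yl)phenoxy]dimethylsilane | CC(C)=CCc1cc(Br)ccc1O[Si](C)(C)C(C)(C)C
F2 | step 9 | {4-[(tert-butyldimethylsilyl)oxy]-3-(3-methylbut-2-en-1-yl)phenyl}boronic acid | OB(O)c1ccc(O[Si](C)(C)C(C)(C)C)c(CC=C(C)C)c1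
F3 | step 9 | (2S)-4'-(tert-butyldimethylsilyloxy)-7-(methoxymethoxy)-6,3'-diprenylflavanone | CC(C)=CCc1cc2c(cc1OCOC)O[C@H](c1ccc(O[Si](C)(C)C(C)(C)C)c(CC=C(C)C)c1)CC2=O
F4 | step 9 | (2S)-4'-hydroxy-7-(methoxymethoxy)-6,3'-diprenylflavanone | CC(C)=CCc1cc2c(cc1OCOC)O[C@H](c1ccc(O)c(CC=C(C)C)c1)CC2=O
F5 | step 9 | 7-O-(methoxymethyl)dinklagin A | CC(C)=CCc1cc2c(cc1OCOC)O[C@H](c1ccc3c(c1)C=CC(C)(C)O3)CC2=O
F6 | step 7 | 4-(methoxymethoxy)-3-(3-methylbut-2-en-1-yl)benzaldehyde | CC(C)=CCc1cc(C=O)ccc1OCOC
F7 | step 7 | (E)-2'-hydroxy-4,4'-bis(methoxymethoxy)-3,5'-diprenylchalcone | CC(C)=CCc1cc(C(=O)/C=C/c2ccc(OCOC)c(CC=C(C)C)c2)c(O)cc1OCOC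
F8 | step 7 | racemic 7,4'-bis(methoxymethoxy)-6,3'-diprenylflavanone | CC(C)=CCc1cc2c(cc1OCOC)OC(c1ccc(OCOC)c(CC=C(C)C)c1)CC2=O
F9 | step 7 | cis-(2R,4R)-7,4'-bis(methoxymethoxy)-6,3'-diprenylflavan-4-ol | CC(C)=CCc1cc2c(cc1OCOC)O[C@@H](c1ccc(OCOC)c(CC=C(C)C)c1)C[C@H]2O
F10 | step 1 | 1-(5-bromo-2,4-dihydroxyphenyl)ethanone | CC(=O)c1cc(Br)c(O)cc1O
F11 | step 1 | 1-[5-bromo-2-hydroxy-4-(methoxymethoxy)phenyl]ethanone | CC(=O)c1cc(Br)c(OCOC)cc1O
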